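**Remark on the chemistry (assumption):** the target has no stereocentre, and with only one ortho substituent on ring A next to the ether oxygen no hindered rotation is assumed. Ring B is numbered C1 (OH), C2 (O-aryl), C3 (Br), C4 (H), C5 (Br), C6 (Br); ring A is numbered C1 (O-aryl), C2 (OMe), C3 (Br), C4 (H), C5 (Br), C6 (H). The aldehyde-to-phenol conversion on ring A is run as a peracid Baeyer–Villiger oxidation, because a methyl ether has no free hydroxyl next to the formyl group for a Dakin reaction under basic peroxide.

## Structural features

The target is a diaryl ether: two benzene rings joined through one oxygen, with no stereocentre. Ring A has only one substituent (OMe) ortho to the ether oxygen, so no axis of hindered rotation needs control. Ring A is a guaiacol-type ring whose two bromines (C3, C5) sit ortho and para to the methoxy oxygen. Ring B is pentasubstituted, and its bromines (C3, C5, C6) are not where electrophilic bromination of a 2-aryloxyphenol would place them (C4 and C6). The fragile groups are the five C–Br bonds, which are open to halogen–metal exchange, to insertion of low-valent transition metals and to base-induced halogen migration, and the acidic polybromophenol. The real difficulty is regiochemical: the two oxygens of ring B must be told apart although each has a bromine neighbour, and the Br/H/Br/Br sequence must be in place without a late bromination. The key step exploits two facts: C3–C6 of ring B are the intact Br, H, Br, Br edge of 1,2,4,5-tetrabromobenzene, and the oxygen-bearing carbons C1 and C2 are neighbours, that is, the two carbons of an aryne. The ether oxygen can therefore be delivered to C2 and a placeholder for the hydroxyl to C1 in one operation.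

## Logic of the disconnections

**19 to 16.** The C1–O bond of ring B in 19 is cut and the hydroxyl is traced back to the iodine of 16. Iodine is chosen because it exchanges with magnesium ahead of every bromine, so the five C–Br bonds can stay untouched. The gain is that the free, acidic phenol appears only in the last step. The demand is a hydroxylation that runs through 17 and 18 at low temperature, with exactly one equivalent of exchange reagent.

**16 to 8 and 12.** The diaryl ether bond C2–O and the C1–I bond of ring B are cut together. This reveals aryne 14, which takes up 13 at C2 and, as aryl anion 15, an iodine atom at C1. The molecule falls into two halves of similar size and no transition metal is needed. The forward step must add 13 to the correct aryne carbon and must trap 15 with iodine faster than 15 loses bromide or picks up a proton.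

**8 to 5 to 4.** The O–S bond and the C2–Si bond of 8 are cut; the silicon is traced back to the oxygen of 5, from which it migrates to carbon through 6 and 7, and 5 comes from 4 by O-silylation. Because 4 is symmetric, its two ortho bromines are equivalent and only ortho versus meta exchange must be controlled. The demand is that the silyl shift in 6 is faster than β-elimination of the neighbouring bromide.

**4 to 1.** The C1–O bond of 4 is cut, leading to 1, which has two equivalent hydrogens, each flanked by two bromines. This ties the whole Br/H/Br/Br edge to a cheap symmetric arene. The forward step must metalate once and trap 2 as 3 before halogen migration or elimination sets in.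

**12 to 10 to 9.** The phenolic C–O bond of 12 is traced back to the formyl C–C bond of 10 (oxidative aryl migration through 11), and the O–CH3 bond of 10 is cut to give 9. Both ring A bromines are then bought in the right places. The demand is aryl migration, not hydride migration, in the peracid step, which the ortho methoxy group supports.

## Other disconnections considered

**Alternative 1:** The cut runs through ring A: its C1–C6 and C3–C4 bonds are broken. Ring A is then assembled from 1-[2,4,5-tribromo-6-(methoxymethoxy)phenoxy]propan-2-one A2 and 2-bromomalonaldehyde A3 by a base-mediated double aldol condensation with loss of two molecules of water. This should give 4-bromo-2-[2,4,5-tribromo-6-(methoxymethoxy)phenoxy]phenol A1.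
- In its favour: the ring A bromine at C5 is built in by A3, the ether oxygen is attached by a simple O-alkylation, and no organometallic intermediate meets a C–Br bond.
- Against it: A1 still needs ortho-bromination of ring A, O-methylation and acetal cleavage. A2 must come from 2,4,5-tribromo-6-(methoxymethoxy)phenol A4, a tribromocatechol in which exactly one of two very similar oxygens is protected, so the ring B problem is moved and not solved, unless A4 is itself made from 4 by ortho exchange and oxidation. A3 is an α-bromo dialdehyde that can alkylate or brominate the enolate of A2, and the electron-poor aryloxide is a leaving group β to the aldol centres.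
- Comparison: on structure this plan is the better one in one respect, since the position of the ether oxygen on ring B is fixed by which oxygen of A4 is free and not by an aryne bias; it is equal in bringing the Br/H/Br/Br edge in ready-made. On mechanism it uses ordinary carbonyl condensations, but this phenol synthesis is well established only for more electrophilic dialdehydes, so its footing is no firmer than that of the aryne coupling. On step economy it is poorer: three steps after the ring-forming step and at least four before it, against seven in all for the chosen plan.

**Alternative 2:** The cut removes the three C–Br bonds of ring B. N-[3-(3,5-dibromo-2-methoxyphenoxy)-4-hydroxyphenyl]acetamide A6, carrying a removable nitrogen at C4, would be tribrominated in one operation with bromine in acetic acid. This should give N-[2,3,6-tribromo-5-(3,5-dibromo-2-methoxyphenoxy)-4-hydroxyphenyl]acetamide A5.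
- In its favour: C4 is blocked and every remaining position of ring B is activated by the hydroxyl, the acetamide or the ether oxygen, so the substitution pattern of A5 follows from exhaustive halogenation. The diaryl ether A6 can be made from 12 on an unhalogenated ring B by conventional means.
- Against it: 4-acetamidophenols such as A6 are easily oxidised by halogens to quinoid products. The last bromines must enter ortho to the acetamide in a crowded, deactivated ring, while C4 and C6 of ring A remain open to over-bromination. Removal of nitrogen from A5 costs N-deacetylation of a doubly ortho-brominated anilide, diazotisation of a 4-aminophenol, which tends to give a stable quinone diazide, and reductive dediazoniation.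
- Comparison: on structure it is the better plan as far as regiochemistry goes, because nothing depends on a modest bias; it is equal in taking ring A unchanged from 12. On mechanism it relies on classical electrophilic substitution, against a new three-component coupling, at the price of oxidation-prone intermediates. On step economy it is poorer: three steps after A5 and about four to reach A6.

**Alternative 3:** The cut takes ring A back to a saturated ketone. Racemic 2-[2,4,5-tribromo-6-(propan-2-yloxy)phenoxy]cyclohexan-1-one A8 would be treated with excess bromine in acetic acid buffered with NaOAc, which aromatises the ring and brominates it at C3 and C5. This should give 2,4-dibromo-6-[2,4,5-tribromo-6-(propan-2-yloxy)phenoxy]phenol A7.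
- In its favour: the ether bond of A8 is formed by alkylating 2,4,5-tribromo-6-(propan-2-yloxy)phenol A9 with racemic 2-chlorocyclohexan-1-one A10, which is unambiguous. The two ring A bromines enter ortho and para to the new hydroxyl, exactly where they are needed, and the plan is metal-free.
- Against it: A9 is again a tribromocatechol with one particular oxygen protected; its sound preparation starts from 4, so no early step is saved. The repeated bromination and dehydrobromination cycles on A8 release strong acid that endangers the isopropyl ether, and the α-bromo ketone intermediates can expel the electron-poor aryloxide. A7 then needs O-methylation and selective cleavage of the isopropyl ether.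
- Comparison: on structure it is the better plan for certainty of the C–O connection, and equal for ring A, whose bromines the chosen plan buys in place. On mechanism it is equal in avoiding transition metals and rests on older chemistry, but under harsher, strongly oxidising conditions. On step economy it is poorer, at about nine steps against seven.

Key step: step 6

## Route

**Step 1**
Reactants: 1 1,2,4,5-tetrabromobenzene
Product: 4 2,3,5,6-tetrabromophenol, via (2,3,5,6-tetrabromophenyl)lithium 2 (not isolated), via lithium triisopropoxy(2,3,5,6-tetrabromophenyl)borate 3 (not isolated)
Conditions: B(OiPr)3, LiN(iPr)2 (1.05 equiv), THF, −78 °C; then AcOH, 30% H2O2, 0 °C → rt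
Reagents that add atoms: hydrogen peroxide, OO (the phenol oxygen of 4); triisopropyl borate, CC(C)OB(OC(C)C)OC(C)C (boron and alkoxy groups of 3 only, none in 4)
Why: Deprotonation with in situ borate trapping, then oxidative C–B to C–O conversion: the hydrogen flanked by two bromines is removed at −78 °C, 2 is intercepted at once by the borate already present so that loss of bromide and halogen migration should not compete, the anionic borate 3 resists a second metalation, and acidic peroxide should give the phenol by 1,2-aryl shift from boron to oxygen.

**Step 2**
Reactants: 4 2,3,5,6-tetrabromophenol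
Product: 5 trimethyl(2,3,5,6-tetrabromophenoxy)silane
Conditions: (Me3Si)2NH, THF, reflux; volatiles removed, used crude
Reagents that add atoms: hexamethyldisilazane, C[Si](C)(C)N[Si](C)(C)C
Why: O-Silylation of an acidic phenol with a disilazane; only ammonia is lost, so the moisture-sensitive silyl ether can be taken on after evaporation.

**Step 3**
Reactants: 5 trimethyl(2,3,5,6-tetrabromophenoxy)silane
Product: 8 3,5,6-tribromo-2-(trimethylsilyl)phenyl trifluoromethanesulfonate, via [3,4,6-tribromo-2-(trimethylsilyloxy)phenyl]lithium 6 (not isolated), via lithium 3,5,6-tribromo-2-(trimethylsilyl)phenolate 7 (not isolated)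
Conditions: n-BuLi (1.0 equiv), THF, −100 → −78 °C; then Tf2O, −100 → −78 °C
Reagents that add atoms: trifluoromethanesulfonic anhydride, O=S(=O)(OS(=O)(=O)C(F)(F)F)C(F)(F)F
Why: Bromine–lithium exchange at one of the two equivalent bromines ortho to oxygen (the carbon flanked by oxygen and bromine gives the best-stabilised aryllithium), then a 1,3-shift of silicon from oxygen to carbon (retro-Brook rearrangement) and O-triflation of phenoxide 7 in the same flask; the intramolecular silyl transfer is expected to outrun loss of bromide from 6.

**Step 4**
Reactants: 9 3,5-dibromo-2-hydroxybenzaldehyde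
Product: 10 3,5-dibromo-2-methoxybenzaldehyde
Conditions: MeI, K2CO3, DMF, rt
Reagents that add atoms: iodomethane, CI
Why: Williamson O-methylation of an acidic, hydrogen-bonded phenol; the aldehyde and the aryl bromides are inert to carbonate and iodomethane.

**Step 5**
Reactants: 10 3,5-dibromo-2-methoxybenzaldehyde
Product: 12 3,5-dibromo-2-methoxyphenol, via 3,5-dibromo-2-methoxyphenyl formate 11 (not isolated)
Conditions: mCPBA, CH2Cl2, 0 °C → rt; then MeOH, Et3N (cat.), rt
Reagents that add atoms: 3-chloroperbenzoic acid, OOC(=O)c1cccc(Cl)c1
Why: Baeyer–Villiger oxidation of an aryl aldehyde (Dakin-type outcome): the ortho methoxy group supports aryl over hydride migration in the peracid adduct, and the aryl formate 11 is cleaved by mild methanolysis.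

**Step 6**
Reactants: 12 3,5-dibromo-2-methoxyphenol (2 equiv); 8 3,5,6-tribromo-2-(trimethylsilyl)phenyl trifluoromethanesulfonate
Product: 16 1,2,5-tribromo-4-(3,5-dibromo-2-methoxyphenoxy)-3-iodobenzene, via potassium 3,5-dibromo-2-methoxyphenolate 13 (not isolated), via 3,4,6-tribromobenzyne 14 (not isolated), via potassium 3,5,6-tribromo-2-(3,5-dibromo-2-methoxyphenoxy)phenide 15 (not isolated)
Conditions: 12, KH, THF, 0 °C; then n-C4F9I (5 equiv), KF, 18-crown-6, slow addition of 8, 0 °C → rt, dark
Reagents that add atoms: nonafluoro-1-iodobutane, FC(F)(F)C(F)(F)C(F)(F)C(F)(F)I (the iodine)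
Why: Proposed new method: fluoride removes the silyl group of 8 while triflate departs from the adjacent carbon, so that aryne 14 forms with its strained bond between C1 and C2 of ring B; phenoxide 13 adds to C2, and the resulting aryl anion 15 at C1 abstracts iodine from n-C4F9I by halophilic attack, after which the nonafluorobutyl anion collapses to octafluorobut-1-ene and fluoride. The nearest established reactions are aryne O-arylations of phenols triggered by fluoride, which end with protonation of the aryl anion, and aryne three-component couplings in which the anion left by a heteroatom nucleophile is captured by a halogen donor or by carbon dioxide; a phenoxide paired with an iodine donor on a polybromoaryne lies outside both. No ring is closed and no stereocentre is formed. The step needs regioselective addition at C2: each aryne carbon has a bromine neighbour, so the bias comes only from the C5 bromine, which is meta to an anion at C1 but para to an anion at C2 and which buttresses the C6 bromine towards C1, and this preference is expected to be modest. The step also needs iodine transfer to outrun loss of bromide from C6 of 15 and bromine abstraction from other polybromoarenes, which the large excess of the fast iodine donor and the slow generation of 14 should secure. Preformed 13 in dry THF keeps proton sources away from 15, and darkness suppresses electron transfer between 13 and the perfluoroalkyl iodide. The excess of 13 allows for what the fluoroalkene by-product may consume, and no transition metal that could insert into a C–Br bond is present.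

**Step 7**
Reactants: 16 1,2,5-tribromo-4-(3,5-dibromo-2-methoxyphenoxy)-3-iodobenzene
Product: 19 3,5,6-tribromo-2-(3,5-dibromo-2-methoxyphenoxy)phenol, via [3,5,6-tribromo-2-(3,5-dibromo-2-methoxyphenoxy)phenyl]magnesium chloride 17 (not isolated), via dimethyl [3,5,6-tribromo-2-(3,5-dibromo-2-methoxyphenoxy)phenyl]boronate 18 (not isolated)
Conditions: iPrMgCl·LiCl (1.05 equiv), THF, −78 → −40 °C; B(OMe)3, −78 → 0 °C; then AcOH, 30% H2O2, 0 °C → rt
Reagents that add atoms: hydrogen peroxide, OO (the phenol oxygen of 19); trimethyl borate, COB(OC)OC (boron and methoxy groups of 18 only, none in 19)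
Why: Iodine–magnesium exchange, borylation and oxidation in one pot: the iodine flanked by oxygen and bromine should exchange at −78 °C well before any bromine, the ortho-bromoarylmagnesium 17 is stable at this temperature, and non-basic peroxide oxidation of 18 avoids base-induced protodeboronation of the doubly ortho-substituted boronate.

## Compound list

1 | 1,2,4,5-tetrabromobenzene | Brc1cc(Br)c(Br)cc1Br | starting material
2 | (2,3,5,6-tetrabromophenyl)lithium | [Li]c1c(Br)c(Br)cc(Br)c1Br | intermediate (not isolated)
3 | lithium triisopropoxy(2,3,5,6-tetrabromophenyl)borate | [Li+].CC(C)O[B-](OC(C)C)(OC(C)C)c1c(Br)c(Br)cc(Br)c1Br | intermediate (not isolated)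
4 | 2,3,5,6-tetrabromophenol | Oc1c(Br)c(Br)cc(Br)c1Br | intermediate
5 | trimethyl(2,3,5,6-tetrabromophenoxy)silane | C[Si](C)(C)Oc1c(Br)c(Br)cc(Br)c1Br | intermediate
6 | [3,4,6-tribromo-2-(trimethylsilyloxy)phenyl]lithium | [Li]c1c(Br)cc(Br)c(Br)c1O[Si](C)(C)C | intermediate (not isolated)
7 | lithium 3,5,6-tribromo-2-(trimethylsilyl)phenolate | [Li+].[O-]c1c(Br)c(Br)cc(Br)c1[Si](C)(C)C | intermediate (not isolated)
8 | 3,5,6-tribromo-2-(trimethylsilyl)phenyl trifluoromethanesulfonate | C[Si](C)(C)c1c(Br)cc(Br)c(Br)c1OS(=O)(=O)C(F)(F)F | intermediate
9 | 3,5-dibromo-2-hydroxybenzaldehyde | O=Cc1cc(Br)cc(Br)c1O | starting material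
10 | 3,5-dibromo-2-methoxybenzaldehyde | COc1c(Br)cc(Br)cc1C=O | intermediate
11 | 3,5-dibromo-2-methoxyphenyl formate | COc1c(Br)cc(Br)cc1OC=O | intermediate (not isolated)
12 | 3,5-dibromo-2-methoxyphenol | COc1c(Br)cc(Br)cc1O | intermediate
13 | potassium 3,5-dibromo-2-methoxyphenolate | [K+].COc1c(Br)cc(Br)cc1[O-] | intermediate (not isolated)
14 | 3,4,6-tribromobenzyne (1,2,4-tribromo-5,6-didehydrobenzene) | BrC1=CC(Br)=C(Br)C#C1 | intermediate (not isolated)
15 | potassium 3,5,6-tribromo-2-(3,5-dibromo-2-methoxyphenoxy)phenide | [K+].COc1c(Br)cc(Br)cc1Oc1c(Br)cc(Br)c(Br)[c-]1 | intermediate (not isolated)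
16 | 1,2,5-tribromo-4-(3,5-dibromo-2-methoxyphenoxy)-3-iodobenzene | COc1c(Br)cc(Br)cc1Oc1c(Br)cc(Br)c(Br)c1I | intermediate
17 | [3,5,6-tribromo-2-(3,5-dibromo-2-methoxyphenoxy)phenyl]magnesium chloride (LiCl complex) | Cl[Mg]c1c(Br)c(Br)cc(Br)c1Oc1cc(Br)cc(Br)c1OC | intermediate (not isolated)
18 | dimethyl [3,5,6-tribromo-2-(3,5-dibromo-2-methoxyphenoxy)phenyl]boronate | COB(OC)c1c(Br)c(Br)cc(Br)c1Oc1cc(Br)cc(Br)c1OC | intermediate (not isolated)
19 | 3,5,6-tribromo-2-(3,5-dibromo-2-methoxyphenoxy)phenol | COc1c(Br)cc(Br)cc1Oc1c(Br)cc(Br)c(Br)c1O | target

## Step count and risks

Total: 7 steps. Longest linear sequence: 5 steps (steps 1, 2, 3, 6, 7, from 1). The ring A branch (steps 4 and 5, from 9) joins at step 6.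

**Step 6 (key step, the one step beyond known chemistry).** Most likely to go wrong: poor regiocontrol in the addition of 13 to 14 (attack at C1 instead of C2), because the two aryne carbons differ only through the remote C5 bromine. Further risks are loss of bromide from 15 or its protonation before iodine transfer, and triflyl transfer from 8 to 13 in place of desilylation. Fallback (known chemistry), setting out from 12 and returning at 19: purchased 1,2,4-tribromo-5-fluorobenzene F1 is deprotonated with LiN(iPr)2 in THF at −78 °C at the hydrogen flanked by fluorine and bromine, expected to be the more acidic of the two, and formylated with DMF to give 3,5,6-tribromo-2-fluorobenzaldehyde F2. In F2 the fluorine is activated by the ortho formyl group, so nucleophilic aromatic substitution by 12 with K2CO3 in DMF should give 3,5,6-tribromo-2-(3,5-dibromo-2-methoxyphenoxy)benzaldehyde F3; the ether oxygen is fixed at C2 by the position of the fluorine in F1. Baeyer–Villiger oxidation of F3 with mCPBA should give 3,5,6-tribromo-2-(3,5-dibromo-2-methoxyphenoxy)phenyl formate F4, and methanolysis of F4 should give 19 directly, without passing through 16.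

**Step 3.** Most likely to go wrong: elimination of bromide from 6, whose lithium has a bromine neighbour, before the silyl shift takes place; or exchange at a bromine meta to oxygen. Fallback, setting out from 4 and returning at 8: 4 is protected with MOMCl and iPr2NEt as 1,2,4,5-tetrabromo-3-(methoxymethoxy)benzene F5. Chelation-directed bromine–magnesium exchange on F5 with iPrMgCl·LiCl at −40 °C gives an arylmagnesium that does not eliminate at this temperature, and silylation with Me3SiOTf should give [3,4,6-tribromo-2-(methoxymethoxy)phenyl]trimethylsilane F6. Acetal cleavage of F6 with HCl in MeOH gives 3,5,6-tribromo-2-(trimethylsilyl)phenol F7, and F7 is converted to 8 with Tf2O and pyridine in CH2Cl2.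

**Step 1.** Most likely to go wrong: halogen migration and loss of bromide from 2 if trapping by the borate lags behind deprotonation, or a second metalation at the remaining ring hydrogen. Fallback, setting out from 1 and returning at 4, by electrophilic substitution in place of anion chemistry: nitration of 1 with fuming HNO3 in H2SO4 gives 1,2,4,5-tetrabromo-3-nitrobenzene F8. Reduction of F8 with Fe in AcOH gives 2,3,5,6-tetrabromoaniline F9. Diazotisation of F9 with NaNO2 in H2SO4/AcOH gives 2,3,5,6-tetrabromobenzenediazonium hydrogensulfate F10, and hydroxydediazoniation of F10 with Cu2O and Cu(NO3)2 in water gives 4.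

**Step 7.** Most likely to go wrong: sluggish borylation of the doubly ortho-substituted, electron-poor arylmagnesium 17 and protodeboronation of 18, both of which replace iodine by hydrogen; with excess reagent, exchange of an activated bromine. Fallback, setting out from 16 and returning at 19, with oxygen delivered directly and no boron: after the same exchange at −78 °C, 17 is treated with tert-butyl perbenzoate, which transfers its tert-butoxy oxygen to carbon and should give 1,2,5-tribromo-3-tert-butoxy-4-(3,5-dibromo-2-methoxyphenoxy)benzene F11. CF3CO2H in CH2Cl2 then cleaves the tert-butyl ether of F11, and not the methyl ether, to give 19.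

## Further compounds

F1 | step 6 | 1,2,4-tribromo-5-fluorobenzene | Fc1cc(Br)c(Br)cc1Br
F2 | step 6 | 3,5,6-tribromo-2-fluorobenzaldehyde | O=Cc1c(F)c(Br)cc(Br)c1Br
F3 | step 6 | 3,5,6-tribromo-2-(3,5-dibromo-2-methoxyphenoxy)benzaldehyde | COc1c(Br)cc(Br)cc1Oc1c(Br)cc(Br)c(Br)c1C=O
F4 | step 6 | 3,5,6-tribromo-2-(3,5-dibromo-2-methoxyphenoxy)phenyl formate | COc1c(Br)cc(Br)cc1Oc1c(Br)cc(Br)c(Br)c1OC=O
F5 | step 3 | 1,2,4,5-tetrabromo-3-(methoxymethoxy)benzene | COCOc1c(Br)c(Br)cc(Br)c1Br
F6 | step 3 | [3,4,6-tribromo-2-(methoxymethoxy)phenyl]trimethylsilane | COCOc1c(Br)c(Br)cc(Br)c1[Si](C)(C)C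
F7 | step 3 | 3,5,6-tribromo-2-(trimethylsilyl)phenol | Oc1c(Br)c(Br)cc(Br)c1[Si](C)(C)C
F8 | step 1 | 1,2,4,5-tetrabromo-3-nitrobenzene | O=[N+]([O-])c1c(Br)c(Br)cc(Br)c1Br
F9 | step 1 | 2,3,5,6-tetrabromoaniline | Nc1c(Br)c(Br)cc(Br)c1Br
F10 | step 1 | 2,3,5,6-tetrabromobenzenediazonium hydrogensulfate | N#[N+]c1c(Br)c(Br)cc(Br)c1Br.OS(=O)(=O)[O-]
F11 | step 7 | 1,2,5-tribromo-3-tert-butoxy-4-(3,5-dibromo-2-methoxyphenoxy)benzene | COc1c(Br)cc(Br)cc1Oc1c(Br)cc(Br)c(Br)c1OC(C)(C)C
A1 | alternative 1 | 4-bromo-2-[2,4,5-tribromo-6-(methoxymethoxy)phenoxy]phenol | Oc1ccc(Br)cc1Oc1c(Br)cc(Br)c(Br)c1OCOC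
A2 | alternative 1 | 1-[2,4,5-tribromo-6-(methoxymethoxy)phenoxy]propan-2-one | CC(=O)COc1c(Br)cc(Br)c(Br)c1OCOC
A3 | alternative 1 | 2-bromomalonaldehyde (2-bromopropanedial) | O=CC(Br)C=O
A4 | alternative 1 | 2,4,5-tribromo-6-(methoxymethoxy)phenol | Oc1c(Br)cc(Br)c(Br)c1OCOC
A5 | alternative 2 | N-[2,3,6-tribromo-5-(3,5-dibromo-2-methoxyphenoxy)-4-hydroxyphenyl]acetamide | COc1c(Br)cc(Br)cc1Oc1c(Br)c(NC(C)=O)c(Br)c(Br)c1O
A6 | alternative 2 | N-[3-(3,5-dibromo-2-methoxyphenoxy)-4-hydroxyphenyl]acetamide | COc1c(Br)cc(Br)cc1Oc1cc(NC(C)=O)ccc1O
A7 | alternative 3 | 2,4-dibromo-6-[2,4,5-tribromo-6-(propan-2-yloxy)phenoxy]phenol | Oc1c(Br)cc(Br)cc1Oc1c(Br)cc(Br)c(Br)c1OC(C)C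
A8 | alternative 3 | 2-[2,4,5-tribromo-6-(propan-2-yloxy)phenoxy]cyclohexan-1-one (racemic) | O=C1CCCCC1Oc1c(Br)cc(Br)c(Br)c1OC(C)C
A9 | alternative 3 | 2,4,5-tribromo-6-(propan-2-yloxy)phenol | Oc1c(Br)cc(Br)c(Br)c1OC(C)C
A10 | alternative 3 | 2-chlorocyclohexan-1-one (racemic) | O=C1CCCCC1Cl
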